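**Retrosynthetic overview**

- Feature: the target has one six-membered quinone ring, numbered C1 (C=O), C2 (OH), C3 (docosyl), C4 (C=O), C5 (OMe), C6 (H). The chain carbon C3 lies between the oxygen-bearing C2 and C4, and C1 and C5 also carry oxygen. With OH on C2 and C4 and OMe on C1 and C5, the ring is mirror-symmetric about the C3···C6 axis.
- Last disconnection: the hydroxy-methoxy-quinone comes from the symmetric 2-docosyl-4,6-dimethoxybenzene-1,3-diol by oxidation with loss of one methyl group; either half of the diol leads to the same product.
- Key disconnection: the C2–O and C4–O bonds come from the two formyl groups of 2-docosyl-4,6-dimethoxybenzene-1,3-dicarbaldehyde by a twofold Dakin oxidation.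
- The dialdehyde comes from 1-docosyl-3,5-dimethoxybenzene by two Rieche formylations beside the chain; that arene comes from a Kumada coupling of docosylmagnesium bromide with 1-bromo-3,5-dimethoxybenzene.
- Ring formation: none. The benzene ring of the aryl bromide is carried through and becomes the quinone ring.

Key step: step 4

Remark on the chemistry: the target has no stereocentre and is drawn as the 2-hydroxy-1,4-quinone, the stable tautomer. The formyl carbons lost in the Dakin step are taken to leave as methyl formate, because the medium is acidic methanol.

**Route**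

Step 1
Reactants: 1 1-bromodocosane; 2 1-bromo-3,5-dimethoxybenzene
Product: 4 1-docosyl-3,5-dimethoxybenzene, via docosylmagnesium bromide 3 (not isolated)
Conditions: 1, Mg, I2 (cat.), THF, reflux; then 2, PdCl2(dppf) (3 mol %), THF, 0 °C → reflux
Reagents that add atoms: none
Why: Kumada–Corriu cross-coupling: the aryl bromide adds oxidatively to zerovalent palladium (formed in the flask from the divalent precatalyst by the Grignard reagent), the primary alkyl group is transferred from magnesium, and the wide bite angle of dppf should make C(sp3)–C(sp2) reductive elimination faster than β-hydride elimination.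

Step 2
Reactants: 4 1-docosyl-3,5-dimethoxybenzene; 5 dichloromethyl methyl ether
Product: 7 2-docosyl-4,6-dimethoxybenzaldehyde, via aryl α-chloro ether 6 (not isolated)
Conditions: 5 (1.2 equiv), TiCl4 (2.2 equiv), CH2Cl2, −10 → 0 °C; then ice–water, 1 M HCl
Reagents that add atoms: water, O
Why: Rieche formylation, an electrophilic aromatic substitution by the chloro(methoxy)methyl cation that TiCl4 releases from 5: attack is expected at the ring carbon beside the chain, which is para to one methoxy group and ortho to the other (the normal site for 5-alkylresorcinol dimethyl ethers, the carbon between the two methoxy groups being the more crowded), and the α-chloro ether 6 is hydrolysed to the aldehyde on aqueous work-up.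

Step 3
Reactants: 7 2-docosyl-4,6-dimethoxybenzaldehyde; 5 dichloromethyl methyl ether
Product: 9 2-docosyl-4,6-dimethoxybenzene-1,3-dicarbaldehyde, via formyl aryl α-chloro ether 8 (not isolated)
Conditions: 5 (3 equiv), TiCl4 (4 equiv), CH2Cl2, 0 °C → reflux; then ice–water, 1 M HCl
Reagents that add atoms: water, O
Why: A second Rieche formylation on a ring that still carries two methoxy donors: the formyl group already present is meta to both free ring carbons and so does not choose between them, the carbon on the other side of the chain is again para to a methoxy group (the orientation that takes 1,3-dimethoxybenzene to its 4,6-dicarbaldehyde), and excess reagent with warming should make up for the deactivation.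

Step 4
Reactants: 9 2-docosyl-4,6-dimethoxybenzene-1,3-dicarbaldehyde
Product: 11 2-docosyl-4,6-dimethoxybenzene-1,3-diol, via aryl diformate 10 (not isolated)
Conditions: 30% aq H2O2 (3 equiv), H2SO4 (cat.), MeOH–CH2Cl2, rt, N2
Reagents that add atoms: hydrogen peroxide, OO
Why: Acid-catalysed addition of H2O2 to each formyl group gives a tetrahedral hydroxy hydroperoxide, whose protonated O–O bond breaks as the aryl carbon shifts from carbon to oxygen, so that the C2–O and C4–O bonds form on both sides of the chain carbon C3 and diformate 10 results; acid-catalysed methanolysis then frees the two phenols as methyl formate leaves. The closest known reaction type is the acid-catalysed Dakin oxidation, a Baeyer–Villiger-type oxidation of ortho- and para-alkoxybenzaldehydes to phenols. No ring is closed and no stereocentre is created. The selectivity needed is aryl over hydride migration at both formyl groups, since a hydride shift would end in a benzoic acid or its methyl ester; each migrating ring carbon is ortho to one methoxy group and para to the other, so it can carry the positive charge that builds up during the shift. The second oxidation should be no slower than the first, because the first replaces an electron-withdrawing formyl group by a donor oxygen. The electron-rich diol is kept under N2 with only a small excess of peroxide and is taken on crude.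

Step 5
Reactants: 11 2-docosyl-4,6-dimethoxybenzene-1,3-diol
Product: 12 3-docosyl-2-hydroxy-5-methoxycyclohexa-2,5-diene-1,4-dione
Conditions: (NH4)2Ce(NO3)6 (2.2 equiv), MeCN–CH2Cl2–H2O, 0 °C
Reagents that add atoms: water, O
Why: Oxidative demethylation of a para-methoxyphenol to a para-quinone by two one-electron oxidations with tetravalent cerium, water adding to the methoxy-bearing carbon and methanol leaving; the pairs C2–OH/C5–OMe and C4–OH/C1–OMe are mirror images, and even an ortho-quinone from either hydroxyl would be only a tautomer of the same hydroxyquinone, so every mode of oxidation should converge on 12.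

**Compound list**

1 | 1-bromodocosane | CCCCCCCCCCCCCCCCCCCCCCBr | starting material
2 | 1-bromo-3,5-dimethoxybenzene | COc1cc(Br)cc(OC)c1 | starting material
3 | docosylmagnesium bromide | CCCCCCCCCCCCCCCCCCCCCC[Mg]Br | intermediate
4 | 1-docosyl-3,5-dimethoxybenzene | CCCCCCCCCCCCCCCCCCCCCCc1cc(OC)cc(OC)c1 | intermediate
5 | dichloromethyl methyl ether | COC(Cl)Cl | starting material
6 | 1-[chloro(methoxy)methyl]-2-docosyl-4,6-dimethoxybenzene (racemic) | CCCCCCCCCCCCCCCCCCCCCCc1cc(OC)cc(OC)c1C(Cl)OC | intermediate
7 | 2-docosyl-4,6-dimethoxybenzaldehyde | CCCCCCCCCCCCCCCCCCCCCCc1cc(OC)cc(OC)c1C=O | intermediate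
8 | 3-[chloro(methoxy)methyl]-2-docosyl-4,6-dimethoxybenzaldehyde (racemic) | CCCCCCCCCCCCCCCCCCCCCCc1c(C=O)c(OC)cc(OC)c1C(Cl)OC | intermediate
9 | 2-docosyl-4,6-dimethoxybenzene-1,3-dicarbaldehyde | CCCCCCCCCCCCCCCCCCCCCCc1c(C=O)c(OC)cc(OC)c1C=O | intermediate
10 | 2-docosyl-4,6-dimethoxy-1,3-phenylene diformate | CCCCCCCCCCCCCCCCCCCCCCc1c(OC=O)c(OC)cc(OC)c1OC=O | intermediate
11 | 2-docosyl-4,6-dimethoxybenzene-1,3-diol | CCCCCCCCCCCCCCCCCCCCCCc1c(O)c(OC)cc(OC)c1O | intermediate
12 | 3-docosyl-2-hydroxy-5-methoxycyclohexa-2,5-diene-1,4-dione | CCCCCCCCCCCCCCCCCCCCCCC1=C(O)C(=O)C=C(OC)C1=O | target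

**Step count**

Total step count: 5. Longest linear sequence: 5 steps (1 or 2 → 12).

**Steps most likely to fail**

Step 4 (key step). A hydride shift instead of the aryl shift may occur at one of the two crowded formyl groups. The sequence may stall after the first oxidation. Excess peroxide may oxidise the very electron-rich diol further. The fallback sets out from 7 and brings in the second oxygen at the quinone stage instead of by a second formyl-to-oxygen migration. A single Dakin oxidation of 7 (30% aq H2O2, H2SO4 cat., MeOH–CH2Cl2) should pass through 2-docosyl-4,6-dimethoxyphenyl formate F1 to 2-docosyl-4,6-dimethoxyphenol F2. Oxidation with (NH4)2Ce(NO3)6 in MeCN–H2O should then give 2-docosyl-6-methoxycyclohexa-2,5-diene-1,4-dione F3. Thiele–Winter acetoxylation (Ac2O, H2SO4 cat.) should add acetate at the ring carbon next to the chain, which is para to the methoxy group and is the β-carbon of the enone that the vinylogous ester does not deactivate, giving 3-docosyl-5-methoxybenzene-1,2,4-triyl triacetate F4. Methanolysis (HCl, MeOH, reflux, N2) should give 3-docosyl-5-methoxybenzene-1,2,4-triol F5, which air should oxidise to the hydroxyquinone. The fallback comes back to the route at 12.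

Step 3. The electrophile may attack the carbon between the two methoxy groups. Conversion of the deactivated ring may be incomplete. The Lewis acid may remove a methyl ether ortho to the formyl group through chelation. The fallback sets out from 4 and puts in both formyl groups through halogen–metal exchange. Twofold bromination (NBS, 2.1 equiv, MeCN, 0 °C → rt), para to each methoxy group, should give 2,4-dibromo-3-docosyl-1,5-dimethoxybenzene F6. Twofold bromine–lithium exchange (t-BuLi, 4.2 equiv, THF, −78 °C) should give (2-docosyl-4,6-dimethoxy-1,3-phenylene)dilithium F7, which is trapped with DMF and worked up with aqueous HCl. The fallback comes back to the route at 9.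

Step 5. Tetravalent cerium may over-oxidise or nitrate the free hydroxyquinone, and the acidic, waxy product may be lost on isolation. The fallback sets out from 11 and separates oxidation from the unmasking of the hydroxyl. Methylation (MeI, K2CO3, acetone, reflux) should give 3-docosyl-1,2,4,5-tetramethoxybenzene F8. Oxidative demethylation with (NH4)2Ce(NO3)6 in MeCN–H2O, a robust reaction of fully etherified arenes, should give 3-docosyl-2,5-dimethoxycyclohexa-2,5-diene-1,4-dione F9 from either para pair of methoxy groups. Hydrolysis of the vinylogous ester methoxy next to the chain (70% HClO4, 1,4-dioxane, rt) should then free the C2 hydroxyl. The fallback comes back to the route at 12.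

**Further compounds**

F1 | step 4 | 2-docosyl-4,6-dimethoxyphenyl formate | CCCCCCCCCCCCCCCCCCCCCCc1cc(OC)cc(OC)c1OC=O
F2 | step 4 | 2-docosyl-4,6-dimethoxyphenol | CCCCCCCCCCCCCCCCCCCCCCc1cc(OC)cc(OC)c1O
F3 | step 4 | 2-docosyl-6-methoxycyclohexa-2,5-diene-1,4-dione | CCCCCCCCCCCCCCCCCCCCCCC1=CC(=O)C=C(OC)C1=O
F4 | step 4 | 3-docosyl-5-methoxybenzene-1,2,4-triyl triacetate | CCCCCCCCCCCCCCCCCCCCCCc1c(OC(C)=O)c(OC(C)=O)cc(OC)c1OC(C)=O
F5 | step 4 | 3-docosyl-5-methoxybenzene-1,2,4-triol | CCCCCCCCCCCCCCCCCCCCCCc1c(O)c(O)cc(OC)c1O
F6 | step 3 | 2,4-dibromo-3-docosyl-1,5-dimethoxybenzene | CCCCCCCCCCCCCCCCCCCCCCc1c(Br)c(OC)cc(OC)c1Br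
F7 | step 3 | (2-docosyl-4,6-dimethoxy-1,3-phenylene)dilithium | CCCCCCCCCCCCCCCCCCCCCCc1c([Li])c(OC)cc(OC)c1[Li]
F8 | step 5 | 3-docosyl-1,2,4,5-tetramethoxybenzene | CCCCCCCCCCCCCCCCCCCCCCc1c(OC)c(OC)cc(OC)c1OC
F9 | step 5 | 3-docosyl-2,5-dimethoxycyclohexa-2,5-diene-1,4-dione | CCCCCCCCCCCCCCCCCCCCCCC1=C(OC)C(=O)C=C(OC)C1=O
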